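**Retrosynthetic overview**
- The quaternary carbon is made last: copper-catalysed enantioselective SN2′ coupling of an E-alkenylalane (from the ring alkyne) with (2E,6E)-farnesyl diethyl phosphate.
- Ring alkyne ⇐ secondary boronic ester (Zweifel-type alkynylation) ⇐ terminal alkene (copper-catalysed Markovnikov borylation sets the CH(CH3) centre).
- The only ring is formed early on that branch: a homologative semipinacol ring expansion (1,2-shift) of (S)-2,2,3-trimethylcyclopentanone by a sparteine-lithiated pentenyl carbamate gives the cyclohexanone and its side-chain stereocentre; methylenation follows.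
- The cyclopentanone comes from 2-methylcyclopent-2-enone by asymmetric conjugate addition and enolate methylation.
- Farnesyl phosphate ⇐ ethyl but-2-ynoate (syn-carbocupration) + homogeraniol, itself from 2,3-dihydrofuran by a cuprate 1,2-metallate rearrangement.

Assumption: (−)-sparteine, the chiral ligands, B2pin2, vinyl bromide and the C1 reagents are treated as reagents; where a ligand enantiomer cannot be fixed here, the one giving the stated descriptor is meant.

**Step 1**
Reactants: 1 2-methylcyclopent-2-en-1-one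
Product: 3 (3S)-2,2,3-trimethylcyclopentan-1-one, via magnesium enolate 2 (not isolated)
Conditions: MeMgBr, Cu(OTf)2 (3 mol %), chiral hydroxyalkyl-imidazolinium chloride (4 mol %, enantiomer giving 3S), Et2O, 0 °C; then MeI, DMPU, 0 °C → rt
Reagents that add atoms: methylmagnesium bromide C[Mg]Br; iodomethane CI
Why: Copper-catalysed asymmetric conjugate addition of the Grignard reagent (the chiral carbene ligand selects the enone face and sets C3 as S) gives the regiodefined enolate 2, whose C-methylation (enolate trapping) builds the gem-dimethyl carbon without touching the new stereocentre.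

**Step 2**
Reactants: 4 pent-4-en-1-ol
Product: 5 pent-4-en-1-yl N,N-diisopropylcarbamate
Conditions: iPr2NCOCl, Et3N, CH2Cl2, reflux
Reagents that add atoms: N,N-diisopropylcarbamoyl chloride CC(C)N(C(C)C)C(Cl)=O
Why: Simple O-carbamoylation of a primary alcohol installs the group that directs the lithiation and later serves as the leaving group.

**Step 3**
Reactants: 5 pent-4-en-1-yl N,N-diisopropylcarbamate, 3 (3S)-2,2,3-trimethylcyclopentan-1-one
Product: 9 (2R,4S)-2-(but-3-en-1-yl)-3,3,4-trimethylcyclohexan-1-one, via lithiated carbamate 6 (not isolated), via lithium alkoxide 7 (not isolated), via aluminium alkoxide 8 (not isolated)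
Conditions: sBuLi, (−)-sparteine, Et2O, −78 °C; 3, −78 °C; then Me2AlCl (4 equiv), toluene, −78 → 0 °C
Reagents that add atoms: none
Why: Proposed new method: a homologative semipinacol ring expansion in which the configurationally stable (S)-lithiated carbamate 6 (sparteine-mediated Hoppe lithiation) adds to ketone 3 with retention, and in the derived aluminium alkoxide 8, with the carbamate carbonyl activated by excess Me2AlCl, the electron-rich quaternary ring carbon shifts 1,2 antiperiplanar to the departing carbamate with inversion, so the six-membered ring is formed and its side-chain stereocentre (2R in 9) is fixed by the sparteine-controlled carbanion and not by the ring; the closest known reactions are the aluminium-promoted pinacol-type rearrangement of β-mesyloxy alcohols and the 1,2-metallate rearrangement of boronate complexes of the same lithiated carbamates, the new elements being an alkoxide as the pushing group and a carbamate as the leaving group.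

**Step 4**
Reactants: 9 (2R,4S)-2-(but-3-en-1-yl)-3,3,4-trimethylcyclohexan-1-one
Product: 10 4-[(1S,3S)-2,2,3-trimethyl-6-methylidenecyclohexyl]but-1-ene
Conditions: CH2Br2, Zn, TiCl4, THF–CH2Cl2, 0 → 25 °C
Reagents that add atoms: dibromomethane BrCBr
Why: Takai–Lombardo methylenation is non-basic, so the epimerisable α-stereocentre survives while the hindered ketone is converted and the terminal alkene stays inert.

**Step 5**
Reactants: 10 4-[(1S,3S)-2,2,3-trimethyl-6-methylidenecyclohexyl]but-1-ene
Product: 11 4,4,5,5-tetramethyl-2-[(2S)-4-[(1S,3S)-2,2,3-trimethyl-6-methylidenecyclohexyl]butan-2-yl]-1,3,2-dioxaborolane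
Conditions: B2pin2, CuCl (5 mol %), bulky silyl-substituted QuinoxP*-type bisphosphine (5 mol %, enantiomer giving S), KOtBu (10 mol %), MeOH (2 equiv), THF, rt
Reagents that add atoms: bis(pinacolato)diboron CC1(C)OB(OC1(C)C)B1OC(C)(C)C(C)(C)O1
Why: Copper-catalysed Markovnikov-selective enantioselective protoboration places boron on the internal carbon of the monosubstituted alkene under ligand control (setting the methyl-bearing centre as S) before methanolysis, and the 1,1-disubstituted exocyclic alkene is far less reactive.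

**Step 6**
Reactants: 11 4,4,5,5-tetramethyl-2-[(2S)-4-[(1S,3S)-2,2,3-trimethyl-6-methylidenecyclohexyl]butan-2-yl]-1,3,2-dioxaborolane
Product: 15 (3S)-3-methyl-5-[(1S,3S)-2,2,3-trimethyl-6-methylidenecyclohexyl]pent-1-yne, via boronate complex 12 (not isolated), via iodoalkyl boronic ester 13 (not isolated), via bromoalkene 14 (not isolated)
Conditions: CH2=CHBr, LiN(iPr)2, THF, −78 °C (11 present); I2, MeOH, −78 °C; NaOMe, MeOH, 0 °C; then Bu4NF·3H2O, DMF, 60 °C (telescoped)
Reagents that add atoms: vinyl bromide C=CBr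
Why: Zweifel-type alkenylation (iodine-triggered stereoretentive 1,2-metallate shift of the secondary alkyl group from boron to the bromovinyl carbon, then anti elimination of boron and iodide) followed by fluoride-induced dehydrobromination gives the terminal alkyne with the C–B stereocentre carried over with retention.

**Step 7**
Reactants: 16 5-bromo-2-methylpent-2-ene, 17 2,3-dihydrofuran
Product: 22 (3E)-4,8-dimethylnona-3,7-dien-1-ol, via homoprenyllithium 18 (not isolated), via lithiodihydrofuran 19 (not isolated), via mixed cuprate 20 (not isolated), via alkenylcopper alkoxide 21 (not isolated)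
Conditions: 16, Li, Et2O, 0 °C; 17, tBuLi, THF, −78 → 0 °C; CuBr·SMe2, Et2O–Me2S, −78 °C → rt; then MeI, 0 °C → rt
Reagents that add atoms: iodomethane CI
Why: In the 1,2-metallate rearrangement of the α-alkoxyalkenyl cuprate the alkyl group migrates from copper to the alkenyl carbon with inversion and ring opening of the dihydrofuran, and methylation of the resulting alkenylcopper with retention fixes the E trisubstituted alkene.

**Step 8**
Reactants: 22 (3E)-4,8-dimethylnona-3,7-dien-1-ol
Product: 23 (6E)-9-bromo-2,6-dimethylnona-2,6-diene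
Conditions: CBr4, PPh3, CH2Cl2, 0 °C
Reagents that add atoms: tetrabromomethane BrC(Br)(Br)Br
Why: Appel bromination of a primary homoallylic alcohol proceeds under neutral conditions without alkene migration.

**Step 9**
Reactants: 23 (6E)-9-bromo-2,6-dimethylnona-2,6-diene, 24 ethyl but-2-ynoate
Product: 28 ethyl (2E,6E)-3,7,11-trimethyldodeca-2,6,10-trienoate, via Grignard reagent 25 (not isolated), via alkylcopper 26 (not isolated), via alkenylcopper 27 (not isolated)
Conditions: Mg, THF; CuBr·SMe2, THF–Me2S, −40 °C; 24, −78 °C; MeOH, −78 °C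
Reagents that add atoms: none
Why: syn-Carbocupration of the ynoate places the alkyl group and copper cis, and protonation at −78 °C before the alkenylcopper can isomerise gives the 2E trisubstituted enoate.

**Step 10**
Reactants: 28 ethyl (2E,6E)-3,7,11-trimethyldodeca-2,6,10-trienoate
Product: 29 (2E,6E)-3,7,11-trimethyldodeca-2,6,10-trien-1-ol
Conditions: iBu2AlH (2.2 equiv), CH2Cl2, −78 → 0 °C; aq. KNaC4H4O6
Reagents that add atoms: none
Why: 1,2-Reduction of the conjugated ester by the aluminium hydride gives the allylic alcohol without touching the alkene geometry.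

**Step 11**
Reactants: 29 (2E,6E)-3,7,11-trimethyldodeca-2,6,10-trien-1-ol
Product: 30 diethyl (2E,6E)-3,7,11-trimethyldodeca-2,6,10-trien-1-yl phosphate
Conditions: ClP(O)(OEt)2, Et3N, DMAP (cat.), CH2Cl2, 0 °C
Reagents that add atoms: diethyl chlorophosphate CCOP(Cl)(=O)OCC
Why: O-Phosphorylation of the primary allylic alcohol gives the leaving group needed for copper-catalysed allylic substitution.

**Step 12**
Reactants: 15 (3S)-3-methyl-5-[(1S,3S)-2,2,3-trimethyl-6-methylidenecyclohexyl]pent-1-yne, 30 diethyl (2E,6E)-3,7,11-trimethyldodeca-2,6,10-trien-1-yl phosphate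
Product: 32 (6E,10S,11E,13S)-10-ethenyl-2,6,10,13-tetramethyl-15-[(1S,3S)-2,2,3-trimethyl-6-methylidenecyclohexyl]pentadeca-2,6,11-triene, via alkenylalane 31 (not isolated)
Conditions: iBu2AlH (1.0 equiv), hexane, 55 °C; then 30, [Ag(L1)]2 (2.5 mol %, L1 = chiral sulfonate-bearing N-heterocyclic carbene, enantiomer giving 10S), CuCl2·2H2O (5 mol %), THF, −15 °C
Reagents that add atoms: none
Why: syn-Hydroalumination of the terminal alkyne gives the E-alkenylalane, and carbene–copper-catalysed enantioselective allylic substitution delivers it SN2′ to one face of C3 of the E trisubstituted phosphate, which forms the quaternary stereocentre (S) with its vinyl group and keeps the E alkene.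

**Compound list**
1 | 2-methylcyclopent-2-en-1-one | CC1=CCCC1=O | starting material
2 | bromomagnesium (3S)-2,3-dimethylcyclopent-1-en-1-olate | Br[Mg]OC1=C(C)[C@@H](C)CC1 | intermediate
3 | (3S)-2,2,3-trimethylcyclopentan-1-one | O=C1CC[C@H](C)C1(C)C | intermediate
4 | pent-4-en-1-ol | C=CCCCO | starting material
5 | pent-4-en-1-yl N,N-diisopropylcarbamate | C=CCCCOC(=O)N(C(C)C)C(C)C | intermediate
6 | (1S)-1-lithiopent-4-en-1-yl N,N-diisopropylcarbamate (sparteine complex) | [Li][C@@H](CCC=C)OC(=O)N(C(C)C)C(C)C | intermediate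
7 | lithium (3S)-1-[(1R)-1-(diisopropylcarbamoyloxy)pent-4-en-1-yl]-2,2,3-trimethylcyclopentan-1-olate (both C1 epimers) | C=CCC[C@@H](OC(=O)N(C(C)C)C(C)C)C1(O[Li])CC[C@H](C)C1(C)C | intermediate
8 | dimethylaluminium alkoxide of the same carbinol | C=CCC[C@@H](OC(=O)N(C(C)C)C(C)C)C1(O[Al](C)C)CC[C@H](C)C1(C)C | intermediate
9 | (2R,4S)-2-(but-3-en-1-yl)-3,3,4-trimethylcyclohexan-1-one | C=CCC[C@H]1C(=O)CC[C@H](C)C1(C)C | intermediate
10 | 4-[(1S,3S)-2,2,3-trimethyl-6-methylidenecyclohexyl]but-1-ene | C=CCC[C@H]1C(=C)CC[C@H](C)C1(C)C | intermediate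
11 | 4,4,5,5-tetramethyl-2-[(2S)-4-[(1S,3S)-2,2,3-trimethyl-6-methylidenecyclohexyl]butan-2-yl]-1,3,2-dioxaborolane | CC1(C)OB(OC1(C)C)[C@@H](C)CC[C@H]2C(=C)CC[C@H](C)C2(C)C | intermediate
12 | lithium (1-bromoethenyl) ate complex of 11 | [Li+].C=C(Br)[B-]1(OC(C)(C)C(C)(C)O1)[C@@H](C)CC[C@H]2C(=C)CC[C@H](C)C2(C)C | intermediate
13 | 2-[(3S)-2-bromo-1-iodo-3-methyl-5-[(1S,3S)-2,2,3-trimethyl-6-methylidenecyclohexyl]pentan-2-yl]-4,4,5,5-tetramethyl-1,3,2-dioxaborolane (C2 epimers) | ICC(Br)(B1OC(C)(C)C(C)(C)O1)[C@@H](C)CC[C@H]2C(=C)CC[C@H](C)C2(C)C | intermediate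
14 | (3S)-2-bromo-3-methyl-5-[(1S,3S)-2,2,3-trimethyl-6-methylidenecyclohexyl]pent-1-ene | C=C(Br)[C@@H](C)CC[C@H]1C(=C)CC[C@H](C)C1(C)C | intermediate
15 | (3S)-3-methyl-5-[(1S,3S)-2,2,3-trimethyl-6-methylidenecyclohexyl]pent-1-yne | C#C[C@@H](C)CC[C@H]1C(=C)CC[C@H](C)C1(C)C | intermediate
16 | 5-bromo-2-methylpent-2-ene | CC(C)=CCCBr | starting material
17 | 2,3-dihydrofuran | C1CC=CO1 | starting material
18 | (4-methylpent-3-en-1-yl)lithium | [Li]CCC=C(C)C | intermediate
19 | (4,5-dihydrofuran-2-yl)lithium | [Li]C1=CCCO1 | intermediate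
20 | lithium (4,5-dihydrofuran-2-yl)(4-methylpent-3-en-1-yl)cuprate | [Li+].CC(C)=CCC[Cu-]C1=CCCO1 | intermediate
21 | lithium (3Z)-4-cuprio-8-methylnona-3,7-dien-1-olate | [Li]OCC/C=C(\[Cu])CCC=C(C)C | intermediate
22 | (3E)-4,8-dimethylnona-3,7-dien-1-ol | OCC/C=C(\C)CCC=C(C)C | intermediate
23 | (6E)-9-bromo-2,6-dimethylnona-2,6-diene | BrCC/C=C(\C)CCC=C(C)C | intermediate
24 | ethyl but-2-ynoate | CC#CC(=O)OCC | starting material
25 | [(3E)-4,8-dimethylnona-3,7-dien-1-yl]magnesium bromide | Br[Mg]CC/C=C(\C)CCC=C(C)C | intermediate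
26 | [(3E)-4,8-dimethylnona-3,7-dien-1-yl]copper | [Cu]CC/C=C(\C)CCC=C(C)C | intermediate
27 | ethyl (2Z,6E)-2-cuprio-3,7,11-trimethyldodeca-2,6,10-trienoate | CCOC(=O)/C([Cu])=C(\C)CC/C=C(\C)CCC=C(C)C | intermediate
28 | ethyl (2E,6E)-3,7,11-trimethyldodeca-2,6,10-trienoate | CCOC(=O)/C=C(\C)CC/C=C(\C)CCC=C(C)C | intermediate
29 | (2E,6E)-3,7,11-trimethyldodeca-2,6,10-trien-1-ol | OC/C=C(\C)CC/C=C(\C)CCC=C(C)C | intermediate
30 | diethyl (2E,6E)-3,7,11-trimethyldodeca-2,6,10-trien-1-yl phosphate | CCOP(=O)(OCC)OC/C=C(\C)CC/C=C(\C)CCC=C(C)C | intermediate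
31 | bis(2-methylpropyl)[(1E,3S)-3-methyl-5-[(1S,3S)-2,2,3-trimethyl-6-methylidenecyclohexyl]pent-1-en-1-yl]alumane | CC(C)C[Al](CC(C)C)/C=C/[C@@H](C)CC[C@H]1C(=C)CC[C@H](C)C1(C)C | intermediate
32 | (6E,10S,11E,13S)-10-ethenyl-2,6,10,13-tetramethyl-15-[(1S,3S)-2,2,3-trimethyl-6-methylidenecyclohexyl]pentadeca-2,6,11-triene | C=C[C@@](C)(/C=C/[C@@H](C)CC[C@H]1C(=C)CC[C@H](C)C1(C)C)CC/C=C(\C)CCC=C(C)C | target

**Step count and risks**
Total step count: 12. Longest linear sequence: 6 steps (1, 3, 4, 5, 6, 12; the branch 7, 8, 9, 10, 11, 12 is equally long).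

Step 3 (the proposed ring expansion) is the most likely to fail. The carbamate may not ionise, the ring CH2 may migrate instead of the quaternary carbon, epoxide closure may compete, and Me2AlCl can add methyl to or promote an ene reaction of product 9 if the mixture is warmed. The fallback uses known chemistry, sets out from 5 and 3 and comes back at 9. The same lithiation and addition (sBuLi, (−)-sparteine, Et2O, −78 °C; then 3) are quenched with MeOH to isolate (1R)-1-[(3S)-1-hydroxy-2,2,3-trimethylcyclopentyl]pent-4-en-1-yl N,N-diisopropylcarbamate F1. LiAlH4 in refluxing THF removes the carbamoyl group to give (1R)-1-[(3S)-1-hydroxy-2,2,3-trimethylcyclopentyl]pent-4-en-1-ol F2. MsCl, Et3N, CH2Cl2, −20 °C sulfonylates only the secondary hydroxyl to give the methanesulfonate F3. Et3Al, CH2Cl2, −78 → 0 °C then effects the established stereospecific pinacol-type rearrangement of a β-mesyloxy alcohol (migration anti to the mesylate, inversion) to give 9.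

Step 5 (Markovnikov protoboration) may give the linear boronate or a low diastereomer ratio on this remote-branched alkene. The fallback sets out from 10 and comes back at 15, bypassing step 6 as well. Zirconium-catalysed asymmetric carboalumination of the terminal alkene (Me3Al, the (NMI)2ZrCl2 enantiomer giving S, (MeAlO)n, CH2Cl2, 0 °C; then O2) gives (2S)-2-methyl-4-[(1S,3S)-2,2,3-trimethyl-6-methylidenecyclohexyl]butan-1-ol F4. Dess–Martin periodinane, NaHCO3, CH2Cl2 gives (2S)-2-methyl-4-[(1S,3S)-2,2,3-trimethyl-6-methylidenecyclohexyl]butanal F5. Ohira–Bestmann homologation (dimethyl (1-diazo-2-oxopropyl)phosphonate, K2CO3, MeOH, 0 °C) gives 15.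

Step 12 (final coupling) uses an α-branched alkenylalane and a polyene phosphate, so SN2′ selectivity, enantiofacial control or isobutyl transfer may be a problem. The fallback sets out from 15 and from Grignard reagent 25 (made from 23 as in step 9) and comes back at 32.
- Hydrozirconation of 15 (Cp2Zr(H)Cl, CH2Cl2), transmetalation with Me2Zn and amino-alcohol-catalysed addition to acetaldehyde give (2S,3E,5S)-5-methyl-7-[(1S,3S)-2,2,3-trimethyl-6-methylidenecyclohexyl]hept-3-en-2-ol F6.
- iPr2NCOCl, NaH, THF gives its N,N-diisopropylcarbamate F7.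
- 25 with 2-isopropoxy-4,4,5,5-tetramethyl-1,3,2-dioxaborolane gives 2-[(3E)-4,8-dimethylnona-3,7-dien-1-yl]-4,4,5,5-tetramethyl-1,3,2-dioxaborolane F8.
- Lithiation of F7 (sBuLi, Et2O, −78 °C), addition of F8 and 1,2-metallate rearrangement (MgBr2·OEt2, MeOH, warm) give the tertiary allylic boronic ester F9. Boron enters with retention and the dienyl chain migrates with inversion.
- Zweifel vinylation (vinyllithium, THF, −78 °C; I2, MeOH; NaOMe) replaces boron by vinyl with retention and gives 32.

**Further compounds**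
F1 | step 3 | (1R)-1-[(3S)-1-hydroxy-2,2,3-trimethylcyclopentyl]pent-4-en-1-yl N,N-diisopropylcarbamate | C=CCC[C@@H](OC(=O)N(C(C)C)C(C)C)C1(O)CC[C@H](C)C1(C)C
F2 | step 3 | (1R)-1-[(3S)-1-hydroxy-2,2,3-trimethylcyclopentyl]pent-4-en-1-ol | C=CCC[C@@H](O)C1(O)CC[C@H](C)C1(C)C
F3 | step 3 | (1R)-1-[(3S)-1-hydroxy-2,2,3-trimethylcyclopentyl]pent-4-en-1-yl methanesulfonate | C=CCC[C@@H](OS(C)(=O)=O)C1(O)CC[C@H](C)C1(C)C
F4 | step 5 | (2S)-2-methyl-4-[(1S,3S)-2,2,3-trimethyl-6-methylidenecyclohexyl]butan-1-ol | OC[C@@H](C)CC[C@H]1C(=C)CC[C@H](C)C1(C)C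
F5 | step 5 | (2S)-2-methyl-4-[(1S,3S)-2,2,3-trimethyl-6-methylidenecyclohexyl]butanal | O=C[C@@H](C)CC[C@H]1C(=C)CC[C@H](C)C1(C)C
F6 | step 12 | (2S,3E,5S)-5-methyl-7-[(1S,3S)-2,2,3-trimethyl-6-methylidenecyclohexyl]hept-3-en-2-ol | C[C@H](O)/C=C/[C@@H](C)CC[C@H]1C(=C)CC[C@H](C)C1(C)C
F7 | step 12 | (2S,3E,5S)-5-methyl-7-[(1S,3S)-2,2,3-trimethyl-6-methylidenecyclohexyl]hept-3-en-2-yl N,N-diisopropylcarbamate | C[C@H](OC(=O)N(C(C)C)C(C)C)/C=C/[C@@H](C)CC[C@H]1C(=C)CC[C@H](C)C1(C)C
F8 | step 12 | 2-[(3E)-4,8-dimethylnona-3,7-dien-1-yl]-4,4,5,5-tetramethyl-1,3,2-dioxaborolane | CC1(C)OB(CC/C=C(\C)CCC=C(C)C)OC1(C)C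
F9 | step 12 | 4,4,5,5-tetramethyl-2-[(6E,10S,11E,13S)-2,6,10,13-tetramethyl-15-[(1S,3S)-2,2,3-trimethyl-6-methylidenecyclohexyl]pentadeca-2,6,11-trien-10-yl]-1,3,2-dioxaborolane | CC1(C)OB(OC1(C)C)[C@@](C)(/C=C/[C@@H](C)CC[C@H]2C(=C)CC[C@H](C)C2(C)C)CC/C=C(\C)CCC=C(C)C
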